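**Retrosynthetic overview**

1. The only ring, the quinone carbocycle, is never built. It is bought as 2,5-dihydroxy-1,4-benzoquinone (1), and only its two oxygen substituents are differentiated (dimethyl ether 2, then mono-hydrolysis through salt 3 to hydroxyquinone 4).
2. Disconnection A, made last and by a new reaction: the ring C3–chain C1′ bond. Compound 4 and henicosan-1-ol (5) go through triol 6, aldehyde 7 and alkylidene 8 to target 9 in a redox-neutral hydrogen-borrowing alkylation.
3. Disconnection B: the O–CH3 bonds. The OH/OMe distinction is fixed before the chain arrives, so the C–C bond formation is regiochemically unambiguous.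
4. Forward order: two C–O manipulations, then the C–C bond. There is no ring-forming step.

Assumption: the target has no stereocentre and no stereogenic double bond (it is achiral), so the compound itself is the "single enantiomer"; the side chain is read as unbranched henicosyl (21 carbons).

**Route**

Step 1
Reactants: 1 2,5-dihydroxy-1,4-benzoquinone
Product: 2 2,5-dimethoxy-1,4-benzoquinone
Conditions: MeOH, conc. HCl (cat.), rt to 50 °C, 16 h; cool, filter
Reagents that add atoms: methanol, CO
Why: Acid-catalysed vinylogous Fischer esterification, in which each ring C–OH carbon is the β-carbon of an enone (a vinylogous carboxylic acid), methanol adds and water leaves, and the sparingly soluble dimethyl ether 2 crystallises and drives the equilibrium (no stereocentre).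

Step 2
Reactants: 2 2,5-dimethoxy-1,4-benzoquinone
Product: 4 2-hydroxy-5-methoxy-1,4-benzoquinone, via sodium 4-methoxy-3,6-dioxocyclohexa-1,4-dien-1-olate 3 (not isolated)
Conditions: NaOH (1.05 equiv, 0.1 M aq., slow addition), THF/H2O, 0 °C to rt, 3 h; then 1 M HCl to pH 1, EtOAc extraction
Reagents that add atoms: sodium hydroxide, [Na+].[OH-]
Why: Vinylogous-ester saponification by addition–elimination of hydroxide at one methoxy-bearing ring carbon stops after one cleavage because the resulting oxidoquinone anion 3 is electron-rich and repels a second hydroxide, and acidification liberates the vinylogous acid 4 (no stereocentre).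

Step 3
Reactants: 4 2-hydroxy-5-methoxy-1,4-benzoquinone; 5 henicosan-1-ol
Product: 9 3-henicosyl-2-hydroxy-5-methoxy-1,4-benzoquinone, via 5-methoxybenzene-1,2,4-triol 6 (not isolated), via henicosanal 7 (not isolated), via 3-henicosylidene-5-methoxycyclohex-5-ene-1,2,4-trione 8 (not isolated)
Conditions: 4 (1.3 equiv), 5 (1.0 equiv), {[(η5-Ph4C4CO)]2H}Ru2(CO)4(μ-H) (Shvo's complex, 2 mol%), NaOAc (10 mol%), 4 Å molecular sieves, 1,4-dioxane, 100 °C, sealed tube, Ar, 24 h
Reagents that add atoms: none
Why: Proposed new method: a redox-neutral hydrogen-borrowing C-alkylation of a hydroxyquinone by a primary alcohol in which the quinone itself is the hydrogen reservoir: the cyclopentadienone complex {[(η5-Ph4C4CO)]2H}Ru2(CO)4(μ-H) dehydrogenates 5 to aldehyde 7 and unloads the two hydrogens onto 4 (quinones are the classical acceptors for its hydride form, giving triol 6), 7 undergoes Knoevenagel condensation only at C3 of the remaining 4 because C3 is the α-carbon of the acidic vinylogous acid whereas C6 belongs to the non-ionisable vinylogous ester, and the strongly electrophilic alkylidene trione 8 is reduced by 6 or by the metal hydride to 9 with return of 4 (the 0.3 equiv excess of 4 guarantees free quinone throughout), so water is the only by-product and no stereocentre is formed; the closest known reaction types are the hydrogen-borrowing C-alkylation of cyclic 1,3-dicarbonyl compounds (4-hydroxycoumarins, barbiturates) with alcohols and the three-component reductive alkylation of hydroxyquinones with aldehydes and Hantzsch ester.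

**Compound list**

1 | 2,5-dihydroxy-1,4-benzoquinone | OC1=CC(=O)C(O)=CC1=O | starting material
2 | 2,5-dimethoxy-1,4-benzoquinone | COC1=CC(=O)C(OC)=CC1=O | intermediate
3 | sodium 4-methoxy-3,6-dioxocyclohexa-1,4-dien-1-olate | [Na+].[O-]C1=CC(=O)C(OC)=CC1=O | intermediate
4 | 2-hydroxy-5-methoxy-1,4-benzoquinone | COC1=CC(=O)C(O)=CC1=O | intermediate
5 | henicosan-1-ol | CCCCCCCCCCCCCCCCCCCCCO | starting material
6 | 5-methoxybenzene-1,2,4-triol | COc1cc(O)c(O)cc1O | intermediate
7 | henicosanal | CCCCCCCCCCCCCCCCCCCCC=O | intermediate
8 | 3-henicosylidene-5-methoxycyclohex-5-ene-1,2,4-trione (transient; alkene geometry undefined and of no consequence) | CCCCCCCCCCCCCCCCCCCCC=C1C(=O)C(=O)C=C(OC)C1=O | intermediate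
9 | 3-henicosyl-2-hydroxy-5-methoxy-1,4-benzoquinone (achiral) | CCCCCCCCCCCCCCCCCCCCCC1=C(O)C(=O)C=C(OC)C1=O | target

**Step count and risks**

Total step count: 3. Longest linear sequence: 3 steps (1 → 2 → 4 → 9); 5 is a purchased partner that enters in step 3.

The three steps most likely to fail:

First, step 3, the proposed new alkylation. Likely failure modes are:
- Tishchenko-type ester formation from 7 on the catalyst.
- Loss of H2, which would leave 8 unreduced.
- Exchange of the C5 methoxy group with 5.
- Addition of a second molecule of 4 to 8.

The fallback uses known chemistry and sets out from 5 and 4. Alcohol 5 is oxidised to henicosanal 7, which is isolated here (2,2,6,6-tetramethylpiperidin-1-oxyl cat., PhI(OAc)2 1.1 equiv, CH2Cl2, rt). Then 4, 7 and diethyl 2,6-dimethyl-1,4-dihydropyridine-3,5-dicarboxylate (Hantzsch ester, 1.2 equiv) are stirred with L-proline (20 mol%) in CH2Cl2 at rt. This is the established organocatalytic three-component reductive alkylation of hydroxyquinones: Knoevenagel condensation at C3 gives 8, and hydride transfer from the dihydropyridine reduces it. The fallback comes back to the route at 9 and makes no compound outside the list (F0).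

Second, step 2. Quinone 2 is poorly soluble, so the dissolved fraction can meet excess hydroxide and be hydrolysed twice back to 1, and 4 is an acidic, water-soluble quinone that is easily lost on extraction. The fallback sets out from 2 and cleaves the other C–O bond: instead of hydroxide attacking the ring carbon, chloride attacks the methyl carbon. Heating 2 with LiCl (1.5 equiv) in DMF at 80 °C effects SN2 O-demethylation, expelling chloromethane and giving lithium 4-methoxy-3,6-dioxocyclohexa-1,4-dien-1-olate F1. A second demethylation would have to expel a dianion, so the reaction stops at the mono-stage. Acidification with 1 M HCl gives 4, where the fallback comes back to the route.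

Third, step 1. The Fischer-type etherification is an equilibrium and can stall at the mono-ether or give low conversion if 2 does not crystallise cleanly. The fallback sets out from 1 and replaces acid-catalysed addition–elimination at the ring carbons by O-alkylation of the oxygen nucleophile. Stirring 1 with Ag2O (1.1 equiv) and MeI (excess) in CHCl3 at rt in the dark methylates both acidic hydroxyl groups irreversibly through the silver salt. The fallback comes back to the route at 2 and makes no compound outside the list (F0).

**Further compounds**

F0 | step 1 | none | none
F1 | step 2 | lithium 4-methoxy-3,6-dioxocyclohexa-1,4-dien-1-olate | [Li+].[O-]C1=CC(=O)C(OC)=CC1=O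
F0 | step 3 | none | none
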